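## Structural features

The target is a flavone. Benzene ring A (C4a, C5, C6, C7, C8, C8a) is fused along C4a–C8a to the 4-pyranone ring C (O1, C2, C3, C4), and ring B (C1'–C6') is joined to ring C by the single bond C2–C1'. Ring A bears no hydrogen: OH at C5 (hydrogen-bonded to the C4 carbonyl), CH3 at C6, OCH3 at C7, CH3 at C8, O1 at C8a and the acyl carbon C4 at C4a. Ring B is a catechol (OH at C3' and C4') with a 3-methylbut-2-enyl (prenyl) group at C5', ortho to the C4' hydroxyl and meta to C1'. There is no stereocentre, and the prenyl double bond ends in two equal methyl groups, so no configuration has to be set. The fragile groups are the catechol and the ortho-prenylphenol: the catechol is oxidised to the ortho-quinone by air in base and by the usual dehydrogenating agents, while the ortho-prenylphenol is closed to a 2,2-dimethylchroman by strong acid or electrophilic halogen and is saturated under hydrogenolysis. The real difficulty is the hexasubstituted ring A, where three oxygens in a 1,3,5 relation must end in three different states (free OH, methyl ether, ring ether) between two C-methyl groups and an acyl group. The key step exploits two facts: C5, C6, C7, C8, C8a, C4a, C4, C3 and C2 form one unbroken chain with oxygen on every second carbon (a poly-beta-carbonyl chain), and ring A is symmetric about the C4a···C7 axis until ring C is closed. Hence the C7 methyl ether can be fixed in a 2-pyrone before ring A exists, and either ortho oxygen may close ring C with the same result.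

## Logic of the disconnections

Flavone numbering is used for the atoms of every precursor.

**15 to 14.** The bonds concerned are O3'–H and O4'–H, which become O–CH2OCH3 in 14. The catechol must be masked because every carbon–carbon bond of the route is made with carbanions or hot methoxide, where a free catecholate would be oxidised and would consume base. The gain is a ring B that is inert to base and to palladium. The demand on the forward step is an acetal cleavage mild enough not to protonate the prenyl double bond.

**14 to 11, by way of 13 and 12 (key disconnection).** The bonds cut are O1–C2 (14 to 13) and C4a–C5 (13 to 12). The ester of 12 is then tied back to the oxygen on C8a as the lactone of 11.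
- These two bonds are the only ones that interrupt the chain C5···C2. When they are cut, rings A and C both disappear and a linear chain is left.
- In 11 the chain is stored with C5 as lactone carbonyl, C7 as methyl enol ether and C8a as enol ester oxygen, so the three ring A oxygens are already different from each other.
- The gain is the step from a bicycle with a hexasubstituted benzene to a monocyclic pyrone with an unbranched side chain. No aromatic substitution on ring A is ever needed.
- In one sentence: rings A and C of 14 are folded in a single operation out of 11 by lactone opening, Claisen condensation of C4a on C5, and cyclodehydration of a ring A oxygen on C2.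
- The demand is acyl–oxygen opening of the lactone, C-acylation at C4a and nowhere else, and no retro-Claisen loss of the chain.

**11 to 6 + 10.** The bond cut is C2–C3. It separates the whole of ring B, as a plain benzoate, from the polyketide half, and makes the route convergent at the latest sensible point. The demand is a carbanion at the terminal carbon C3 of 6 in the presence of the more acidic C4a methylene. This calls for a dianion, and for base to absorb the acidity of the product.

**6 to 5 + 2.** The bond cut is C4–C4a. It removes a two-carbon unit and leaves a pyrone whose only acidic position is the methyl group that becomes C4a. The demand is site-selective deprotonation among three ring methyl groups and mono-acylation.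

**5 to 4 to 3.** The bonds cut are O7–CH3 and the lactone bond between the oxygen on C8a and C5. The first cut places the only O-methylation of ring A on a compound with a single acidic OH. The second turns the heterocycle into an open 3,5-dioxo ester. The demand is alkylation at the oxygen on C7 and not at the lactone carbonyl oxygen, and O-acylation rather than C-acylation in the ring closure.

**3 to 1 + 2.** The bond cut is C8–C8a. Compound 1 already holds C5, C6, C7, C8 and both C-methyl groups in the right places, so the two methyl groups of ring A are bought and not introduced. The demand is acylation at the gamma-carbon of a beta-keto ester.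

**10 to 8 + 9, and 8 to 7.** The bonds cut are C5'–CH2 of the prenyl group and the two O–CH2 bonds of the acetals. The halogen of 7 marks C5' unambiguously, which electrophilic prenylation of a catechol could not do. The demand is coupling at the primary end of the allylic unit.

## Other disconnections considered

**Alternative 1:** the first plan that comes to mind.
- *Cut:* O1–C2 and C2–C3.
- *Forward key step:* Claisen–Schmidt condensation of 1-(2,6-dihydroxy-4-methoxy-3,5-dimethylphenyl)ethan-1-one A1 with 3,4-bis(methoxymethoxy)-5-prenylbenzaldehyde A2 to chalcone A3, then oxidative cyclisation (I2, DMSO, above 100 °C).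
- *Ground for preferring the chosen plan:* the key step touches only ring C, while the hard part, ring A, is hidden in A1. A1 would need two C-methylations and one selective O-methylation of a phloroglucinol-type arene, a class whose anions tend to run on to geminally dialkylated, dearomatised products. The closing oxidation generates electrophilic iodine and HI at high temperature. By mechanism these are the reagents that attack a prenyl group next to an acetal-protected phenol. The step count would be no lower.

**Alternative 2:** direct union of rings C and B.
- *Cut:* C2–C1'.
- *Forward key step:* Pd(OAc)2-catalysed oxidative coupling of the C2–H bond of 5-hydroxy-7-methoxy-6,8-dimethyl-4H-chromen-4-one A4 with 1,2-bis(methoxymethoxy)-3-prenylbenzene A5. The partner reacts either through its own C5–H bond or after sterically controlled C–H borylation ([Ir(OMe)(cod)]2, 4,4'-di-tert-butyl-2,2'-bipyridine, B2pin2) to the boronate A6. The site in A5 is explained by the pattern: C5 is the only position of the 1,2,3-trisubstituted ring with no ortho substituent.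
- *Ground for preferring the chosen plan:* only one bond is gained, and ring A and ring C must still be made by the classical route before the coupling. Divalent palladium with a silver or copper oxidant in hot carboxylic acid is also a reagent for allylic C–H oxidation and Wacker-type attack on the trisubstituted alkene. The free C5–OH/C4=O chelate site can hold the catalyst away from C2.

**Alternative 3:** three-component assembly of ring C.
- *Cut:* C4–C4a, C3–C4 and O1–C2.
- *Forward key step:* carbonylative Sonogashira coupling of 2-iodo-5-methoxy-4,6-dimethylbenzene-1,3-diol A7 with 5-ethynyl-1,2-bis(methoxymethoxy)-3-prenylbenzene A8 under carbon monoxide to ynone A9, which closes to the flavone.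
- *Ground for preferring the chosen plan:* oxidative addition and CO insertion would have to take place at a very electron-rich carbon flanked by two ortho oxygens, where reduction of the C–I bond is the expected competitor. The ynone can close in the 5-exo mode (aurone) as well as in the 6-endo mode. A7 again presupposes a finished pentasubstituted ring A, and A8 costs two homologation steps more than the benzoate used here.

Key step: step 8

Remark on the chemistry: 7 and 9 are taken as commercial. Compounds 3, 11, 12 and 13 are written as keto tautomers. The stereocentres of 3 and 12 are enolisable, disappear in the next event and are left unspecified.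

## Steps

**Step 1**
Reactants: 1 ethyl 2-methyl-3-oxopentanoate; 2 N-methoxy-N-methylacetamide
Product: 3 ethyl 2,4-dimethyl-3,5-dioxohexanoate
Conditions: LiN(i-Pr)2 (2.2 equiv), THF, −78 to 0 °C; 2, −78 to 0 °C; 1 M HCl
Reagents that add atoms: none
Why: Gamma-acylation of a beta-keto ester dianion combined with the Weinreb ketone synthesis: the less stabilised C4 carbanion is the more nucleophilic site, and the chelated tetrahedral adduct persists until the quench, so the more acidic product cannot protonate the dianion. 3 is a mixture of diastereomers and enols, which is of no consequence because both centres become sp2 in step 2.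

**Step 2**
Reactants: 3 ethyl 2,4-dimethyl-3,5-dioxohexanoate
Product: 4 4-hydroxy-3,5,6-trimethyl-2H-pyran-2-one
Conditions: DBU (1.0 equiv), toluene, reflux; acidic wash
Reagents that add atoms: none
Why: Base-induced lactonisation of a 3,5-dioxo ester: the enolate oxygen of the C5 ketone acylates on the ester (6-exo-trig) and the product is withdrawn as the stabilised pyronolate. DBU is too weak to form the terminal methyl carbanion that a competing carbocyclisation would need.

**Step 3**
Reactants: 4 4-hydroxy-3,5,6-trimethyl-2H-pyran-2-one
Product: 5 4-methoxy-3,5,6-trimethyl-2H-pyran-2-one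
Conditions: Me2SO4, K2CO3, acetone, reflux
Reagents that add atoms: dimethyl sulfate, COS(=O)(=O)OC
Why: O-alkylation of the pyronolate anion with a hard electrophile; in the anion the charge is highest on the C4 oxygen, which should favour the 4-methoxy-2-pyrone, whereas the isomeric 2-methoxy-4-pyrone is the expected product only when the neutral pyrone is alkylated at its carbonyl oxygen. C-alkylation at C3 would destroy the conjugated ring and is disfavoured with a sulfate.

**Step 4**
Reactants: 5 4-methoxy-3,5,6-trimethyl-2H-pyran-2-one; 2 N-methoxy-N-methylacetamide
Product: 6 4-methoxy-3,5-dimethyl-6-(2-oxopropyl)-2H-pyran-2-one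
Conditions: LiN(i-Pr)2 (1.1 equiv), THF, −78 °C; 2, −78 to −20 °C; 1 M HCl
Reagents that add atoms: none
Why: Vinylogous deprotonation and Weinreb ketone synthesis: only the methyl group at pyrone C6 is conjugated through both ring double bonds with the lactone carbonyl, while the methyl groups at pyrone C3 and C5 are cross-conjugated and not acidic. The extended enolate reacts at the exocyclic carbon because attack through a ring carbon would create a quaternary centre and break the conjugation, and the stable tetrahedral adduct prevents double acylation.

**Step 5**
Reactants: 7 methyl 3-bromo-4,5-dihydroxybenzoate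
Product: 8 methyl 3-bromo-4,5-bis(methoxymethoxy)benzoate
Conditions: NaH (2.4 equiv), MOMCl (2.4 equiv), DMF, 0 °C to rt
Reagents that add atoms: chloromethyl methyl ether, COCCl
Why: Williamson-type alkylation of the catechol dianion with a highly reactive alpha-chloro ether. Ester and aryl bromide are inert under these conditions.

**Step 6**
Reactants: 8 methyl 3-bromo-4,5-bis(methoxymethoxy)benzoate; 9 4,4,5,5-tetramethyl-2-(3-methylbut-2-en-1-yl)-1,3,2-dioxaborolane
Product: 10 methyl 3,4-bis(methoxymethoxy)-5-(3-methylbut-2-en-1-yl)benzoate
Conditions: Pd(dppf)Cl2 (5 mol %), K2CO3, 1,4-dioxane/H2O, 80 °C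
Reagents that add atoms: none
Why: Suzuki–Miyaura coupling of an allylic boronate: after transmetalation the sigma-allyl palladium species interconvert through the pi-allyl form, and with the wide-bite-angle dppf ligand reductive elimination should occur at the unhindered primary terminus to give the linear prenyl group. MOM ethers and the benzoate tolerate aqueous carbonate at this temperature.

**Step 7**
Reactants: 6 4-methoxy-3,5-dimethyl-6-(2-oxopropyl)-2H-pyran-2-one; 10 methyl 3,4-bis(methoxymethoxy)-5-(3-methylbut-2-en-1-yl)benzoate
Product: 11 6-{4-[3,4-bis(methoxymethoxy)-5-(3-methylbut-2-en-1-yl)phenyl]-2,4-dioxobutyl}-4-methoxy-3,5-dimethyl-2H-pyran-2-one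
Conditions: 6, LiN(i-Pr)2 (3.2 equiv), THF, −78 to −20 °C; 10, −78 °C to rt; AcOH, 0 °C
Reagents that add atoms: none
Why: Terminal aroylation of a 1,3-dicarbonyl-type dianion (crossed Claisen condensation): the first equivalent of base removes the doubly activated C4a proton, the second a proton of the C3 methyl group, and the less stabilised C3 carbanion attacks the ester. The third equivalent takes up the new acidic proton of the product, so the dianion is not spent as a base. The negatively charged pyrone is a poor electrophile, and MOM ethers and the prenyl group are inert.

**Step 8**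
Reactants: 11 6-{4-[3,4-bis(methoxymethoxy)-5-(3-methylbut-2-en-1-yl)phenyl]-2,4-dioxobutyl}-4-methoxy-3,5-dimethyl-2H-pyran-2-one
Product: 14 2-[3,4-bis(methoxymethoxy)-5-(3-methylbut-2-en-1-yl)phenyl]-5-hydroxy-7-methoxy-6,8-dimethyl-4H-chromen-4-one, via ring-opened trioxo ester 12 (not isolated), via aryl beta-diketone 13 (not isolated)
Conditions: Mg(OMe)2 (6 equiv), MeOH, reflux, argon; then AcOH (excess), 60 °C
Reagents that add atoms: magnesium methoxide, [Mg+2].C[O-].C[O-] (its methoxide is held only in intermediate 12 and leaves again on the way to 13; no atom of it stays in 14)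
Why: Mg(OMe)2 first binds the most acidic site, the C2/C4 beta-diketone of the side chain, as a magnesium chelate, which leaves the pyrone ring uncharged, so that methoxide can add to the lactone carbonyl (future C5) and expel the enolate oxygen on C8a to give 12, in which the ester and C8 stay cis on the C6=C7 double bond as they were in the ring. In 12 the methylene C4a lies between two ketones, and its magnesium enolate attacks the ester carbonyl in a Dieckmann-type Claisen condensation (6-exo-trig, allowed for the enolendo as well as the enolexo form of the enolate), methoxide leaves, and tautomerisation gives the aromatic ring A of 13, an irreversible sink held as a magnesium phenoxide chelate. On acidification one of the two equivalent ortho hydroxyl groups adds to the C2 ketone (6-exo-trig hemiketal) and loss of water closes ring C, while the other hydroxyl becomes the chelated C5–OH. The closest known reaction type is the magnesium methoxide induced rearrangement of 6-(2-oxoalkyl)-2-pyrones bearing oxygen at C4 into acylphloroglucinols, followed by the cyclodehydration of ortho-hydroxyaryl beta-diketones that ends a Baker–Venkataraman flavone synthesis. Claisen versus aldol folding is decided by the substrate, since the aldol mode would need C6 as the nucleophile, and C6 is the methyl-bearing alpha-carbon of a beta-methoxyacrylate that can neither be enolised nor end in an arene. Between the two active methylenes only C4a can react productively, because C3 would reach the ester through an eight-membered ring and its attack on C7 would have to displace methoxide from a tetrasubstituted, donor-deactivated carbon. Exchange of the C7 methoxy group is degenerate because base and solvent are methoxide and methanol, chelation of the fully enolised chain should suppress retro-Claisen cleavage, and MOM ethers and the prenyl group are inert to methoxide and to warm AcOH. No stereocentre is formed, and the labile C8 centre of 12 disappears on aromatisation.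

**Step 9**
Reactants: 14 2-[3,4-bis(methoxymethoxy)-5-(3-methylbut-2-en-1-yl)phenyl]-5-hydroxy-7-methoxy-6,8-dimethyl-4H-chromen-4-one
Product: 15 2-[3,4-dihydroxy-5-(3-methylbut-2-en-1-yl)phenyl]-5-hydroxy-7-methoxy-6,8-dimethyl-4H-chromen-4-one (target)
Conditions: HCl (1.25 M in MeOH), 40 °C, argon
Reagents that add atoms: none
Why: Acid-catalysed acetal exchange with methanol through the oxocarbenium ion, which forms far more easily than the tertiary cation from protonation of the trisubstituted alkene, so dilute acid at low temperature should free the catechol before the prenyl group reacts. The aryl methyl ether and the flavone core are inert, and argon protects the catechol.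

## Compound list

1 | ethyl 2-methyl-3-oxopentanoate | CCC(=O)C(C)C(=O)OCC | starting material
2 | N-methoxy-N-methylacetamide | CC(=O)N(C)OC | starting material
3 | ethyl 2,4-dimethyl-3,5-dioxohexanoate | CC(=O)C(C)C(=O)C(C)C(=O)OCC | intermediate
4 | 4-hydroxy-3,5,6-trimethyl-2H-pyran-2-one | Cc1oc(=O)c(C)c(O)c1C | intermediate
5 | 4-methoxy-3,5,6-trimethyl-2H-pyran-2-one | COc1c(C)c(C)oc(=O)c1C | intermediate
6 | 4-methoxy-3,5-dimethyl-6-(2-oxopropyl)-2H-pyran-2-one | COc1c(C)c(CC(C)=O)oc(=O)c1C | intermediate
7 | methyl 3-bromo-4,5-dihydroxybenzoate | COC(=O)c1cc(O)c(O)c(Br)c1 | starting material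
8 | methyl 3-bromo-4,5-bis(methoxymethoxy)benzoate | COCOc1cc(cc(Br)c1OCOC)C(=O)OC | intermediate
9 | 4,4,5,5-tetramethyl-2-(3-methylbut-2-en-1-yl)-1,3,2-dioxaborolane | CC(C)=CCB1OC(C)(C)C(C)(C)O1 | starting material
10 | methyl 3,4-bis(methoxymethoxy)-5-(3-methylbut-2-en-1-yl)benzoate | COCOc1cc(cc(CC=C(C)C)c1OCOC)C(=O)OC | intermediate
11 | 6-{4-[3,4-bis(methoxymethoxy)-5-(3-methylbut-2-en-1-yl)phenyl]-2,4-dioxobutyl}-4-methoxy-3,5-dimethyl-2H-pyran-2-one | COCOc1cc(cc(CC=C(C)C)c1OCOC)C(=O)CC(=O)Cc1oc(=O)c(C)c(OC)c1C | intermediate
12 | methyl (2E)-9-[3,4-bis(methoxymethoxy)-5-(3-methylbut-2-en-1-yl)phenyl]-3-methoxy-2,4-dimethyl-5,7,9-trioxonon-2-enoate (C4 labile) | COC(=O)/C(C)=C(/OC)C(C)C(=O)CC(=O)CC(=O)c1cc(OCOC)c(OCOC)c(CC=C(C)C)c1 | intermediate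
13 | 1-[3,4-bis(methoxymethoxy)-5-(3-methylbut-2-en-1-yl)phenyl]-3-(2,6-dihydroxy-4-methoxy-3,5-dimethylphenyl)propane-1,3-dione | COc1c(C)c(O)c(C(=O)CC(=O)c2cc(OCOC)c(OCOC)c(CC=C(C)C)c2)c(O)c1C | intermediate
14 | 2-[3,4-bis(methoxymethoxy)-5-(3-methylbut-2-en-1-yl)phenyl]-5-hydroxy-7-methoxy-6,8-dimethyl-4H-chromen-4-one | COCOc1cc(cc(CC=C(C)C)c1OCOC)-c1cc(=O)c2c(O)c(C)c(OC)c(C)c2o1 | intermediate
15 | 2-[3,4-dihydroxy-5-(3-methylbut-2-en-1-yl)phenyl]-5-hydroxy-7-methoxy-6,8-dimethyl-4H-chromen-4-one | COc1c(C)c(O)c2c(=O)cc(-c3cc(O)c(O)c(CC=C(C)C)c3)oc2c1C | target

## Step count and least certain steps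

Total step count: 9. Longest linear sequence: 7 (steps 1, 2, 3, 4, 7, 8, 9). Steps 5 and 6 form the second branch.

**Step 8 (key step).**
- *What may go wrong:* methanolysis of the lactone may be too slow if the C4a position is deprotonated as well, because the charge is then pushed into the pyrone carbonyl. Methoxide may also cleave the chain by retro-Claisen reaction before the ring is opened. Any chain that has been opened but has not undergone the Claisen step would close on acidification through its C8a, C4 and C2 oxygens to a monocyclic 4-pyranone instead.
- *Fallback:* it sets out from 6 and 10 and comes back to the route at 13. The ring transformation is carried out first on the short-chain compound 6 (Mg(OMe)2, MeOH, reflux), which has a single carbanion site and no cleavable triketone. This gives 1-(2,6-dihydroxy-4-methoxy-3,5-dimethylphenyl)ethan-1-one F1 (identical with A1). The trilithio derivative of F1 (LiN(SiMe3)2, THF) is then acylated at its methyl carbon by 10 in a crossed Claisen condensation to give 13, which is dehydrated to 14 with AcOH as in step 8. Ring A is still made from the pyrone, but the chain is completed afterwards.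

**Step 7.**
- *What may go wrong:* addition of the dianion to the electron-rich, hence sluggish, benzoate may be slow. Proton transfer from the product, or attack of the carbanion on the lactone of a second molecule, could then take over.
- *Fallback:* it sets out from 10 and 6 and comes back at 11. It replaces the acylation by an aldol addition and an oxidation. Reduction of 10 with i-Bu2AlH gives [3,4-bis(methoxymethoxy)-5-(3-methylbut-2-en-1-yl)phenyl]methanol F2, and MnO2 gives 3,4-bis(methoxymethoxy)-5-(3-methylbut-2-en-1-yl)benzaldehyde F3 (identical with A2). The dianion of 6 adds to this much stronger electrophile without forming an acidic product, to give racemic 6-{4-[3,4-bis(methoxymethoxy)-5-(3-methylbut-2-en-1-yl)phenyl]-4-hydroxy-2-oxobutyl}-4-methoxy-3,5-dimethyl-2H-pyran-2-one F4. Dess–Martin periodinane then oxidises the carbinol to 11.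

**Step 6.**
- *What may go wrong:* coupling with allylic transposition at the tertiary end of the allyl unit, protodeboronation of 9, or migration of the double bond into conjugation with the ring by palladium hydride.
- *Fallback:* it sets out from 8 and comes back at 10. Suzuki–Miyaura coupling with allylboronic acid pinacol ester, whose two termini are equivalent, gives methyl 3,4-bis(methoxymethoxy)-5-(prop-2-en-1-yl)benzoate F5. Cross-metathesis with 2-methylbut-2-ene (second-generation Grubbs catalyst, CH2Cl2, 40 °C) then builds the trisubstituted alkene of 10.

**Step 3.**
- *What may go wrong:* methylation at the lactone carbonyl oxygen instead of the C4 oxygen, which is shielded by two flanking methyl groups. This would move the methyl ether to the wrong ring A oxygen in the end.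
- *Fallback:* it sets out from 4 and comes back at 5. It forms the C4–O bond from the other side. PBr3 in DMF gives 4-bromo-3,5,6-trimethyl-2H-pyran-2-one F6, and NaOMe in MeOH replaces the halogen by addition–elimination at C4. The position of the methoxy group is then fixed by the position of the halogen.

**Step 9.**
- *What may go wrong:* protonation of the prenyl double bond with capture by the freed C4' hydroxyl (chroman closure) or by methanol, and air oxidation of the catechol during isolation.
- *Fallback:* it sets out from 7 and comes back at 15. It removes the acid step altogether by using silyl ethers that fall off in the key step.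
  1. TBSCl and imidazole give methyl 3-bromo-4,5-bis(tert-butyldimethylsilyloxy)benzoate F7.
  2. A neutral Stille coupling (tributyl(3-methylbut-2-en-1-yl)stannane, Pd(PPh3)4, toluene, 100 °C) gives methyl 3,4-bis(tert-butyldimethylsilyloxy)-5-(3-methylbut-2-en-1-yl)benzoate F8.
  3. The dianion of 6 is aroylated as in step 7 to give 6-{4-[3,4-bis(tert-butyldimethylsilyloxy)-5-(3-methylbut-2-en-1-yl)phenyl]-2,4-dioxobutyl}-4-methoxy-3,5-dimethyl-2H-pyran-2-one F9.
  4. Mg(OMe)2 in refluxing MeOH under argon refolds the chain and methanolyses both aryl silyl ethers to 1-[3,4-dihydroxy-5-(3-methylbut-2-en-1-yl)phenyl]-3-(2,6-dihydroxy-4-methoxy-3,5-dimethylphenyl)propane-1,3-dione F10.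
  5. F10 closes to 15 with nothing stronger than AcOH.

## Further compounds

F1 | step 8 | 1-(2,6-dihydroxy-4-methoxy-3,5-dimethylphenyl)ethan-1-one | COc1c(C)c(O)c(C(C)=O)c(O)c1C
F2 | step 7 | [3,4-bis(methoxymethoxy)-5-(3-methylbut-2-en-1-yl)phenyl]methanol | COCOc1cc(CO)cc(CC=C(C)C)c1OCOC
F3 | step 7 | 3,4-bis(methoxymethoxy)-5-(3-methylbut-2-en-1-yl)benzaldehyde | COCOc1cc(C=O)cc(CC=C(C)C)c1OCOC
F4 | step 7 | 6-{4-[3,4-bis(methoxymethoxy)-5-(3-methylbut-2-en-1-yl)phenyl]-4-hydroxy-2-oxobutyl}-4-methoxy-3,5-dimethyl-2H-pyran-2-one (racemic) | COCOc1cc(cc(CC=C(C)C)c1OCOC)C(O)CC(=O)Cc1oc(=O)c(C)c(OC)c1C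
F5 | step 6 | methyl 3,4-bis(methoxymethoxy)-5-(prop-2-en-1-yl)benzoate | COCOc1cc(cc(CC=C)c1OCOC)C(=O)OC
F6 | step 3 | 4-bromo-3,5,6-trimethyl-2H-pyran-2-one | Cc1oc(=O)c(C)c(Br)c1C
F7 | step 9 | methyl 3-bromo-4,5-bis(tert-butyldimethylsilyloxy)benzoate | COC(=O)c1cc(Br)c(O[Si](C)(C)C(C)(C)C)c(O[Si](C)(C)C(C)(C)C)c1
F8 | step 9 | methyl 3,4-bis(tert-butyldimethylsilyloxy)-5-(3-methylbut-2-en-1-yl)benzoate | COC(=O)c1cc(CC=C(C)C)c(O[Si](C)(C)C(C)(C)C)c(O[Si](C)(C)C(C)(C)C)c1
F9 | step 9 | 6-{4-[3,4-bis(tert-butyldimethylsilyloxy)-5-(3-methylbut-2-en-1-yl)phenyl]-2,4-dioxobutyl}-4-methoxy-3,5-dimethyl-2H-pyran-2-one | COc1c(C)c(CC(=O)CC(=O)c2cc(CC=C(C)C)c(O[Si](C)(C)C(C)(C)C)c(O[Si](C)(C)C(C)(C)C)c2)oc(=O)c1C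
F10 | step 9 | 1-[3,4-dihydroxy-5-(3-methylbut-2-en-1-yl)phenyl]-3-(2,6-dihydroxy-4-methoxy-3,5-dimethylphenyl)propane-1,3-dione | COc1c(C)c(O)c(C(=O)CC(=O)c2cc(O)c(O)c(CC=C(C)C)c2)c(O)c1C
A1 | alternative 1 | 1-(2,6-dihydroxy-4-methoxy-3,5-dimethylphenyl)ethan-1-one | COc1c(C)c(O)c(C(C)=O)c(O)c1C
A2 | alternative 1 | 3,4-bis(methoxymethoxy)-5-(3-methylbut-2-en-1-yl)benzaldehyde | COCOc1cc(C=O)cc(CC=C(C)C)c1OCOC
A3 | alternative 1 | (E)-3-[3,4-bis(methoxymethoxy)-5-(3-methylbut-2-en-1-yl)phenyl]-1-(2,6-dihydroxy-4-methoxy-3,5-dimethylphenyl)prop-2-en-1-one | COc1c(C)c(O)c(C(=O)/C=C/c2cc(OCOC)c(OCOC)c(CC=C(C)C)c2)c(O)c1C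
A4 | alternative 2 | 5-hydroxy-7-methoxy-6,8-dimethyl-4H-chromen-4-one | COc1c(C)c(O)c2c(=O)ccoc2c1C
A5 | alternative 2 | 1,2-bis(methoxymethoxy)-3-(3-methylbut-2-en-1-yl)benzene | COCOc1cccc(CC=C(C)C)c1OCOC
A6 | alternative 2 | 2-[3,4-bis(methoxymethoxy)-5-(3-methylbut-2-en-1-yl)phenyl]-4,4,5,5-tetramethyl-1,3,2-dioxaborolane | COCOc1cc(cc(CC=C(C)C)c1OCOC)B1OC(C)(C)C(C)(C)O1
A7 | alternative 3 | 2-iodo-5-methoxy-4,6-dimethylbenzene-1,3-diol | COc1c(C)c(O)c(I)c(O)c1C
A8 | alternative 3 | 5-ethynyl-1,2-bis(methoxymethoxy)-3-(3-methylbut-2-en-1-yl)benzene | C#Cc1cc(OCOC)c(OCOC)c(CC=C(C)C)c1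
A9 | alternative 3 | 3-[3,4-bis(methoxymethoxy)-5-(3-methylbut-2-en-1-yl)phenyl]-1-(2,6-dihydroxy-4-methoxy-3,5-dimethylphenyl)prop-2-yn-1-one | COc1c(C)c(O)c(C(=O)C#Cc2cc(OCOC)c(OCOC)c(CC=C(C)C)c2)c(O)c1C
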